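**Retrosynthetic overview**
1. Target ⇐ (6R)-allylic alcohol by invertive deoxychlorination; the ten-membered ring ⇐ Nozaki–Hiyama–Kishi closure of C5–C6 (2-iodoalkene + C6 aldehyde), with C6 then fixed by oxidation and CBS reduction.
2. γ-Lactone (C7, C8, C17) ⇐ chelation-controlled Reformatsky addition to a C8 vinyl ketone, kinetic iodolactonisation and lactone-enolate methylation; a lipase frees the C6 hydroxyl late, one primary acetate among four.
3. C9 ⇐ Felkin–Anh alkynylation of a C9 aldehyde; C11/C12 cis-diol ⇐ OsO4 on a ring 1,3-diene; C2 ⇐ CBS reduction.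
4. Cyclohexene core (C1 and C10 together) ⇐ catalytic asymmetric Diels–Alder reaction of 2-silyloxybutadiene with ethyl (E)-3-methyl-4-oxobut-2-enoate.
5. Ring order: six-membered carbocycle, then γ-lactone, then ten-membered ring.

Positions use briarane numbering: C1 quaternary ring carbon (Me-15), C2–C9 ten-membered-ring carbons, C10 ring-fusion CH, C11–C14 cyclohexene, C16 exocyclic CH2 on C5, C17/C18/C19 lactone CH/CH3/C=O, C20 methyl on C11.

Assumption: the (R)-oxazaborolidinium catalyst of step 2 is taken to give the enantiomeric series shown; if the facial sense is the opposite, its commercial enantiomer is used and nothing else changes.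

**Route**

Step 1
Reactants: 1 but-3-en-2-one
Product: 2 2-(triisopropylsilyloxy)buta-1,3-diene
Conditions: iPr3SiOTf, Et3N, CH2Cl2, 0 °C to rt
Reagents that add atoms: triisopropylsilyl trifluoromethanesulfonate, CC(C)[Si](C(C)C)(C(C)C)OS(=O)(=O)C(F)(F)F
Why: Soft enolisation and O-silylation (silyl enol ether formation) turn the enone into a robust electron-rich diene; no stereocentre is formed.

Step 2
Reactants: 2 2-(triisopropylsilyloxy)buta-1,3-diene; 3 ethyl (E)-3-methyl-4-oxobut-2-enoate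
Product: 4 ethyl (1S,6S)-6-formyl-6-methyl-3-(triisopropylsilyloxy)cyclohex-3-ene-1-carboxylate
Conditions: (R)-o-tolyl-CBS-oxazaborolidine/HNTf2 (20 mol%), CH2Cl2, −78 to −40 °C
Reagents that add atoms: none
Why: Catalytic asymmetric Diels–Alder reaction with a chiral oxazaborolidinium Lewis acid: the boron-bound formyl group directs the diene CH2 next to the silyloxy carbon onto C10 ("para" adduct), the E-dienophile places CHO and CO2Et trans, and the catalyst shields one enal face, so C1 and C10 are set together.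

Step 3
Reactants: 4 Diels–Alder aldehyde ester; 5 (4-bromobut-1-yn-1-yl)triisopropylsilane
Product: 7 C2 carbinol (both C2 epimers), via butynylmagnesium bromide 6 (not isolated)
Conditions: Mg, THF, 40 °C; then 4, THF, −78 °C; aq. NH4Cl
Reagents that add atoms: none
Why: Grignard addition to the non-enolisable neopentyl aldehyde at −78 °C leaves the ester and silyl enol ether untouched; the C2 ratio is irrelevant because C2 is oxidised next.

Step 4
Reactants: 7 C2 carbinol
Product: 8 C2 ketone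
Conditions: Dess–Martin periodinane, NaHCO3, CH2Cl2, 0 °C to rt
Reagents that add atoms: none
Why: Dess–Martin oxidation erases the uncontrolled C2 centre under buffered conditions that spare the silyl enol ether and cannot epimerise C10.

Step 5
Reactants: 8 C2 ketone
Product: 9 (2R)-alcohol
Conditions: (S)-Me-CBS-oxazaborolidine (0.3 equiv), catecholborane, toluene, −78 to −40 °C
Reagents that add atoms: none
Why: Corey–Bakshi–Shibata reduction: the quaternary C1 is the large and the CH2CH2 chain the small ketone substituent, so the (S)-catalyst gives the (2R)-carbinol under reagent control, and catecholborane does not hydroborate the silylalkyne.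

Step 6
Reactants: 9 (2R)-alcohol
Product: 10 O2-triethylsilyl ether
Conditions: Et3SiOTf, 2,6-lutidine, CH2Cl2, −78 °C
Reagents that add atoms: triethylsilyl trifluoromethanesulfonate, CC[Si](CC)(CC)OS(=O)(=O)C(F)(F)F
Why: Silylation under non-basic conditions protects the hindered carbinol before it can lactonise onto the C9 ester.

Step 7
Reactants: 10 O2-triethylsilyl ether
Product: 11 C9 primary alcohol
Conditions: LiAlH4, Et2O, 0 °C
Reagents that add atoms: none
Why: Hydride reduction of the ester to the primary alcohol; silyl ethers, silyl enol ether and silylalkyne are inert.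

Step 8
Reactants: 11 C9 primary alcohol
Product: 12 C9 aldehyde
Conditions: Dess–Martin periodinane, NaHCO3, CH2Cl2, 0 °C
Reagents that add atoms: none
Why: Buffered Dess–Martin oxidation gives the α-branched aldehyde without epimerising C10.

Step 9
Reactants: 12 C9 aldehyde; 13 lithium (trimethylsilyl)acetylide
Product: 14 (9R)-propargylic alcohol
Conditions: THF, −78 °C; aq. NH4Cl
Reagents that add atoms: none
Why: Felkin–Anh 1,2-addition: the quaternary C1 is the large α-substituent anti to the incoming acetylide and C11H2 the medium one, which gives the (9R)-carbinol.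

Step 10
Reactants: 14 (9R)-propargylic alcohol
Product: 15 O9-(4-methoxybenzyl) ether
Conditions: NaH, 4-MeOC6H4CH2Br, Bu4NI (cat.), THF, 0 °C to rt
Reagents that add atoms: 4-methoxybenzyl bromide, COc1ccc(CBr)cc1
Why: Williamson etherification installs an ether that survives the ring chemistry and later acts as the chelating group at C9.

Step 11
Reactants: 15 O9-(4-methoxybenzyl) ether
Product: 16 C12 enone
Conditions: Pd(OAc)2 (1.05 equiv), MeCN, 40 °C
Reagents that add atoms: none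
Why: Saegusa–Ito oxidation of the regiodefined silyl enol ether places the enone double bond at C13=C14 only.

Step 12
Reactants: 16 C12 enone
Product: 18 C11-methyl enone (both C11 epimers), via lithium dienolate 17 (not isolated)
Conditions: LiN(iPr)2, THF, −78 °C; then MeI, DMPU, −78 to −40 °C
Reagents that add atoms: iodomethane, CI
Why: Kinetic α'-deprotonation (C1 is quaternary, so there is no γ-proton) and enolate alkylation install C20; the C11 configuration is irrelevant because C11 becomes sp2 in the next step.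

Step 13
Reactants: 18 C11-methyl enone
Product: 20 dienyl triflate, via potassium dienolate 19 (not isolated)
Conditions: KN(SiMe3)2, THF, −78 °C; then PhNTf2, −78 to 0 °C
Reagents that add atoms: N-phenylbis(trifluoromethanesulfonimide), O=S(=O)(N(c1ccccc1)S(=O)(=O)C(F)(F)F)C(F)(F)F
Why: O-triflation of the cross-conjugated dienolate (enol triflate formation) fixes the C11=C12 double bond.

Step 14
Reactants: 20 dienyl triflate
Product: 21 ring 1,3-diene
Conditions: Pd(OAc)2 (5 mol%), PPh3, Bu3N, HCO2H, DMF, 60 °C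
Reagents that add atoms: none
Why: Palladium-catalysed formate reduction of the alkenyl triflate gives the diene without touching the silylalkynes or the benzylic ether.

Step 15
Reactants: 21 ring 1,3-diene
Product: 22 (11S,12R)-cis-diol
Conditions: OsO4 (2 mol%), NMO, acetone/H2O, 0 °C
Reagents that add atoms: N-methylmorpholine N-oxide, C[N+]1([O-])CCOCC1; water, O
Why: Upjohn dihydroxylation picks the electron-rich trisubstituted C11=C12 alkene and adds syn from the face opposite the C10 side chain (the face also left open by the C1 methyl), setting C11 and C12 as the cis-diol.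

Step 16
Reactants: 22 cis-diol
Product: 23 acetonide
Conditions: 2-methoxypropene, PPTS (cat.), CH2Cl2, 0 °C
Reagents that add atoms: 2-methoxypropene, COC(C)=C
Why: Ketalisation of the cis-1,2-diol protects the tertiary and secondary hydroxyls for the base and organometallic steps that follow.

Step 17
Reactants: 23 acetonide
Product: 24 terminal alkyne
Conditions: K2CO3, MeOH, rt
Reagents that add atoms: none
Why: Methanolysis cleaves only the trimethylsilyl alkyne; the triisopropylsilyl alkyne and the silyl ether stay.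

Step 18
Reactants: 24 terminal alkyne
Product: 25 C8 methyl ketone
Conditions: Ph3PAuNTf2 (2 mol%), 1,4-dioxane/H2O, 60 °C
Reagents that add atoms: water, O
Why: Gold-catalysed Markovnikov hydration of the terminal alkyne gives the C8 ketone; the hindered internal silylalkyne does not react.

Step 19
Reactants: 25 C8 methyl ketone
Product: 29 C8 vinyl ketone, via lithium enolate 26 (not isolated), via Mannich base 27 (not isolated), via trimethylammonium iodide 28 (not isolated)
Conditions: LiN(iPr)2, THF, −78 °C; CH2=NMe2+ I−, −78 to 0 °C; MeI, CH2Cl2, rt; aq. NaHCO3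
Reagents that add atoms: N,N-dimethylmethyleneiminium iodide, C=[N+](C)C.[I-]
Why: Mannich reaction of the kinetic methyl enolate with Eschenmoser's salt, then quaternisation and elimination (α-methylenation), adds C6 and gives the vinyl ketone without touching C9.

Step 20
Reactants: 29 C8 vinyl ketone; 30 ethyl bromoacetate
Product: 32 β-hydroxy ester, via Reformatsky reagent 31 (not isolated)
Conditions: Zn, Me3SiCl (cat.), THF, 40 °C; then 29, THF, −40 to 0 °C; aq. NH4Cl
Reagents that add atoms: none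
Why: Reformatsky reaction: the zinc enolate adds 1,2 to the Cram chelate between the ketone and the C9 ether oxygen, from the face away from C10, which sets the C8 tertiary carbinol (O8 and O9 syn).

Step 21
Reactants: 32 β-hydroxy ester
Product: 34 iodolactone, via lithium carboxylate 33 (not isolated)
Conditions: LiOH, THF/H2O, 0 °C; then NaHCO3, I2, MeCN/H2O, 0 °C, dark
Reagents that add atoms: lithium hydroxide, [Li+].[OH-]; iodine, II
Why: Saponification then kinetic iodolactonisation (5-exo, anti addition) with the allylic hydroxyl in the alkene plane closes the γ-lactone with CH2I cis to the 8-OH and trans to the bulky C9 branch, setting C7.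

Step 22
Reactants: 34 iodolactone
Product: 36 17-methyl iodolactone, via dilithium alkoxide enolate 35 (not isolated)
Conditions: LiN(iPr)2 (2.2 equiv), THF, −78 °C; then MeI, −78 to −50 °C; aq. NH4Cl
Reagents that add atoms: iodomethane, CI
Why: Alkylation of the lactone enolate occurs on the face opposite the C9 branch at C8, so Me-18 ends cis to the 8-OH (17R); at −78 °C the primary iodide is inert.

Step 23
Reactants: 36 17-methyl iodolactone
Product: 37 C6 acetate
Conditions: CsOAc, 18-crown-6, DMF, 60 °C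
Reagents that add atoms: caesium acetate, [Cs+].CC(=O)[O-]
Why: SN2 displacement of the primary iodide by acetate turns C6 into a protected alcohol.

Step 24
Reactants: 37 C6 acetate
Product: 39 C5 terminal alkyne, via silver acetylide 38 (not isolated)
Conditions: AgF, MeCN, rt, dark; then 1 M HCl, 0 °C
Reagents that add atoms: none
Why: Fluoride-induced C(sp)–Si cleavage through the silver acetylide removes the triisopropylsilyl group while the triethylsilyl ether, acetonide and acetate survive.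

Step 25
Reactants: 39 C5 terminal alkyne
Product: 40 9-alcohol
Conditions: DDQ, CH2Cl2/pH 7 buffer, 0 °C
Reagents that add atoms: none
Why: Oxidative cleavage of the 4-methoxybenzyl ether frees the 9-OH under neutral conditions.

Step 26
Reactants: 40 9-alcohol
Product: 41 pentaol C6 acetate
Conditions: AcOH/H2O (4:1), 45 °C
Reagents that add atoms: none
Why: Mild acid hydrolysis removes the triethylsilyl ether and the acetonide together; the primary acetate and the lactone are stable.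

Step 27
Reactants: 41 pentaol C6 acetate
Product: 42 tetraacetate
Conditions: Ac2O, pyridine, DMAP (cat.), CH2Cl2, 0 °C to rt
Reagents that add atoms: acetic anhydride, CC(=O)OC(C)=O
Why: Acylation takes the three secondary hydroxyls (C2, C9, C12); the tertiary 8- and 11-hydroxyls are too hindered to react.

Step 28
Reactants: 42 tetraacetate
Product: 43 1,1-disubstituted vinylsilane
Conditions: [Cp*Ru(MeCN)3]PF6 (5 mol%), Et3SiH, CH2Cl2, 0 °C to rt
Reagents that add atoms: triethylsilane, CC[SiH](CC)CC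
Why: Ruthenium-catalysed Markovnikov hydrosilylation of the terminal alkyne puts silicon on C5 and tolerates esters and free tertiary alcohols.

Step 29
Reactants: 43 vinylsilane
Product: 44 2-iodoalkene
Conditions: N-iodosuccinimide, (CF3)2CHOH, 0 °C
Reagents that add atoms: N-iodosuccinimide, O=C1CCC(=O)N1I
Why: Ipso iododesilylation replaces silicon by iodine at C5 and gives the coupling partner for ring closure.

Step 30
Reactants: 44 2-iodoalkene tetraacetate
Product: 45 C6 primary alcohol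
Conditions: lipase (immobilised Candida antarctica lipase B), phosphate buffer pH 7/acetone (9:1), 30 °C
Reagents that add atoms: none
Why: Enzymatic ester hydrolysis: the lipase accepts only the unhindered primary acetate, so the three hindered secondary acetates and the γ-lactone stay intact, which no chemical hydrolysis does reliably.

Step 31
Reactants: 45 C6 primary alcohol
Product: 46 C6 aldehyde
Conditions: Dess–Martin periodinane, NaHCO3, CH2Cl2, 0 °C
Reagents that add atoms: none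
Why: Neutral Dess–Martin oxidation gives the α-acyloxy aldehyde without epimerising C7; it is used at once.

Step 32
Reactants: 46 C6 aldehyde
Product: 47 macrocyclic allylic alcohol (both C6 epimers)
Conditions: CrCl2 (15 equiv), NiCl2 (0.3 equiv), DMSO/THF (3:1), 0.002 M, rt
Reagents that add atoms: none
Why: Intramolecular Nozaki–Hiyama–Kishi coupling of the 2-iodoalkene with the aldehyde forms C5–C6, the ten-membered ring and the exocyclic methylene in one step and tolerates acetates, lactone and free hydroxyls; the C6 epimers converge in steps 33 and 34.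

Step 33
Reactants: 47 macrocyclic allylic alcohol
Product: 48 C6 enone
Conditions: Dess–Martin periodinane, NaHCO3, CH2Cl2, 0 °C
Reagents that add atoms: none
Why: Oxidation of the only secondary alcohol merges both C6 epimers into one α-methylene ketone under non-basic conditions.

Step 34
Reactants: 48 C6 enone
Product: 49 (6R)-allylic alcohol
Conditions: (R)-Me-CBS-oxazaborolidine (1 equiv), catecholborane, CH2Cl2/toluene, −78 °C
Reagents that add atoms: none
Why: Corey–Bakshi–Shibata 1,2-reduction with the alkenyl group as the large substituent gives the (6R)-carbinol, the same sense as polar Felkin–Anh attack anti to the C7 oxygen.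

Step 35
Reactants: 49 (6R)-allylic alcohol
Product: 50 target CNP0259091.2
Conditions: PPh3, Cl3CCOCCl3, 2,6-di-tert-butylpyridine, CH2Cl2, −20 to 0 °C
Reagents that add atoms: hexachloroacetone, ClC(Cl)(Cl)C(=O)C(Cl)(Cl)Cl
Why: Appel-type deoxychlorination: chloride displaces the oxyphosphonium leaving group by SN2 with inversion and without allylic transposition, giving the (6S)-chloride; the hindered tertiary alcohols do not react.

**Compound list**

1 | but-3-en-2-one (methyl vinyl ketone) | CC(=O)C=C | starting material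
2 | 2-(triisopropylsilyloxy)buta-1,3-diene | C=CC(=C)O[Si](C(C)C)(C(C)C)C(C)C | intermediate
3 | ethyl (E)-3-methyl-4-oxobut-2-enoate | CCOC(=O)/C=C(\C)C=O | starting material
4 | ethyl (1S,6S)-6-formyl-6-methyl-3-(triisopropylsilyloxy)cyclohex-3-ene-1-carboxylate (CHO and CO2Et trans; ring C6 and C1 are C1 and C10 of the target) | O=C[C@@]1(C)CC=C(O[Si](C(C)C)(C(C)C)C(C)C)C[C@@H]1C(=O)OCC | intermediate
5 | (4-bromobut-1-yn-1-yl)triisopropylsilane | BrCCC#C[Si](C(C)C)(C(C)C)C(C)C | starting material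
6 | [4-(triisopropylsilyl)but-3-yn-1-yl]magnesium bromide | Br[Mg]CCC#C[Si](C(C)C)(C(C)C)C(C)C | intermediate
7 | ethyl (1S,6S)-6-[1-hydroxy-5-(triisopropylsilyl)pent-4-yn-1-yl]-6-methyl-3-(triisopropylsilyloxy)cyclohex-3-ene-1-carboxylate, both carbinol (C2) epimers | CC(C)[Si](C(C)C)(C(C)C)C#CCCC(O)[C@@]1(C)CC=C(O[Si](C(C)C)(C(C)C)C(C)C)C[C@@H]1C(=O)OCC | intermediate
8 | ethyl (1S,6S)-6-methyl-6-[5-(triisopropylsilyl)pent-4-ynoyl]-3-(triisopropylsilyloxy)cyclohex-3-ene-1-carboxylate (C2 ketone) | CC(C)[Si](C(C)C)(C(C)C)C#CCCC(=O)[C@@]1(C)CC=C(O[Si](C(C)C)(C(C)C)C(C)C)C[C@@H]1C(=O)OCC | intermediate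
9 | ethyl (1S,6S)-6-[(1R)-1-hydroxy-5-(triisopropylsilyl)pent-4-yn-1-yl]-6-methyl-3-(triisopropylsilyloxy)cyclohex-3-ene-1-carboxylate ((2R)-alcohol) | CC(C)[Si](C(C)C)(C(C)C)C#CCC[C@@H](O)[C@@]1(C)CC=C(O[Si](C(C)C)(C(C)C)C(C)C)C[C@@H]1C(=O)OCC | intermediate
10 | 9 as its O2-triethylsilyl ether | CC(C)[Si](C(C)C)(C(C)C)C#CCC[C@@H](O[Si](CC)(CC)CC)[C@@]1(C)CC=C(O[Si](C(C)C)(C(C)C)C(C)C)C[C@@H]1C(=O)OCC | intermediate
11 | 10 with CO2Et reduced to CH2OH (C9 primary alcohol) | CC(C)[Si](C(C)C)(C(C)C)C#CCC[C@@H](O[Si](CC)(CC)CC)[C@@]1(C)CC=C(O[Si](C(C)C)(C(C)C)C(C)C)C[C@@H]1CO | intermediate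
12 | C9 aldehyde (CH2OH of 11 oxidised to CHO) | CC(C)[Si](C(C)C)(C(C)C)C#CCC[C@@H](O[Si](CC)(CC)CC)[C@@]1(C)CC=C(O[Si](C(C)C)(C(C)C)C(C)C)C[C@@H]1C=O | intermediate
13 | lithium (trimethylsilyl)acetylide | [Li]C#C[Si](C)(C)C | starting material
14 | (9R)-propargylic alcohol: 12 with CHO replaced by (R)-CH(OH)C≡C-SiMe3 | CC(C)[Si](C(C)C)(C(C)C)C#CCC[C@@H](O[Si](CC)(CC)CC)[C@@]1(C)CC=C(O[Si](C(C)C)(C(C)C)C(C)C)C[C@@H]1[C@@H](O)C#C[Si](C)(C)C | intermediate
15 | O9-(4-methoxybenzyl) ether of 14 | CC(C)[Si](C(C)C)(C(C)C)C#CCC[C@@H](O[Si](CC)(CC)CC)[C@@]1(C)CC=C(O[Si](C(C)C)(C(C)C)C(C)C)C[C@@H]1[C@@H](OCc2ccc(OC)cc2)C#C[Si](C)(C)C | intermediate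
16 | cyclohex-2-enone: 15 with the silyl enol ether replaced by C12=O conjugated to C13=C14 | CC(C)[Si](C(C)C)(C(C)C)C#CCC[C@@H](O[Si](CC)(CC)CC)[C@@]1(C)C=CC(=O)C[C@@H]1[C@@H](OCc2ccc(OC)cc2)C#C[Si](C)(C)C | intermediate
17 | lithium cross-conjugated dienolate of 16 (C11=C12-OLi) | CC(C)[Si](C(C)C)(C(C)C)C#CCC[C@@H](O[Si](CC)(CC)CC)[C@@]1(C)C=CC(O[Li])=C[C@@H]1[C@@H](OCc2ccc(OC)cc2)C#C[Si](C)(C)C | intermediate
18 | 16 methylated at C11, both C11 epimers | CC(C)[Si](C(C)C)(C(C)C)C#CCC[C@@H](O[Si](CC)(CC)CC)[C@@]1(C)C=CC(=O)C(C)[C@@H]1[C@@H](OCc2ccc(OC)cc2)C#C[Si](C)(C)C | intermediate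
19 | potassium dienolate of 18 (C11(Me)=C12-OK) | CC(C)[Si](C(C)C)(C(C)C)C#CCC[C@@H](O[Si](CC)(CC)CC)[C@@]1(C)C=CC(O[K])=C(C)[C@@H]1[C@@H](OCc2ccc(OC)cc2)C#C[Si](C)(C)C | intermediate
20 | dienyl triflate (C11(Me)=C12(OTf), C13=C14) | CC(C)[Si](C(C)C)(C(C)C)C#CCC[C@@H](O[Si](CC)(CC)CC)[C@@]1(C)C=CC(OS(=O)(=O)C(F)(F)F)=C(C)[C@@H]1[C@@H](OCc2ccc(OC)cc2)C#C[Si](C)(C)C | intermediate
21 | cyclohexa-1,3-diene (C11(Me)=C12H-C13H=C14H) | CC(C)[Si](C(C)C)(C(C)C)C#CCC[C@@H](O[Si](CC)(CC)CC)[C@@]1(C)C=CC=C(C)[C@@H]1[C@@H](OCc2ccc(OC)cc2)C#C[Si](C)(C)C | intermediate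
22 | (11S,12R)-cis-diol, both hydroxyls on the ring face opposite the C10 side chain | CC(C)[Si](C(C)C)(C(C)C)C#CCC[C@@H](O[Si](CC)(CC)CC)[C@@]1(C)C=C[C@@H](O)[C@@](C)(O)[C@@H]1[C@@H](OCc2ccc(OC)cc2)C#C[Si](C)(C)C | intermediate
23 | 11,12-O-isopropylidene acetal of 22 | CC(C)[Si](C(C)C)(C(C)C)C#CCC[C@@H](O[Si](CC)(CC)CC)[C@@]1(C)C=C[C@@H](OC(C)(C)O2)[C@]2(C)[C@@H]1[C@@H](OCc3ccc(OC)cc3)C#C[Si](C)(C)C | intermediate
24 | 23 without the trimethylsilyl group (terminal alkyne on C9) | CC(C)[Si](C(C)C)(C(C)C)C#CCC[C@@H](O[Si](CC)(CC)CC)[C@@]1(C)C=C[C@@H](OC(C)(C)O2)[C@]2(C)[C@@H]1[C@@H](OCc3ccc(OC)cc3)C#C | intermediate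
25 | C8 methyl ketone (C9-CH(OPMB)-C(=O)CH3) | CC(C)[Si](C(C)C)(C(C)C)C#CCC[C@@H](O[Si](CC)(CC)CC)[C@@]1(C)C=C[C@@H](OC(C)(C)O2)[C@]2(C)[C@@H]1[C@@H](OCc3ccc(OC)cc3)C(C)=O | intermediate
26 | lithium enolate of 25 (CH2=C(OLi)) | CC(C)[Si](C(C)C)(C(C)C)C#CCC[C@@H](O[Si](CC)(CC)CC)[C@@]1(C)C=C[C@@H](OC(C)(C)O2)[C@]2(C)[C@@H]1[C@@H](OCc3ccc(OC)cc3)C(=C)O[Li] | intermediate
27 | Mannich base (C8(=O)CH2CH2NMe2) | CC(C)[Si](C(C)C)(C(C)C)C#CCC[C@@H](O[Si](CC)(CC)CC)[C@@]1(C)C=C[C@@H](OC(C)(C)O2)[C@]2(C)[C@@H]1[C@@H](OCc3ccc(OC)cc3)C(=O)CCN(C)C | intermediate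
28 | methiodide of 27 (trimethylammonium iodide) | CC(C)[Si](C(C)C)(C(C)C)C#CCC[C@@H](O[Si](CC)(CC)CC)[C@@]1(C)C=C[C@@H](OC(C)(C)O2)[C@]2(C)[C@@H]1[C@@H](OCc3ccc(OC)cc3)C(=O)CC[N+](C)(C)C.[I-] | intermediate
29 | C8 vinyl ketone (C9-CH(OPMB)-C(=O)CH=CH2) | CC(C)[Si](C(C)C)(C(C)C)C#CCC[C@@H](O[Si](CC)(CC)CC)[C@@]1(C)C=C[C@@H](OC(C)(C)O2)[C@]2(C)[C@@H]1[C@@H](OCc3ccc(OC)cc3)C(=O)C=C | intermediate
30 | ethyl bromoacetate | CCOC(=O)CBr | starting material
31 | (2-ethoxy-2-oxoethyl)zinc bromide | CCOC(=O)C[Zn]Br | intermediate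
32 | β-hydroxy ester: tertiary C8 carbinol carrying vinyl (C7=C6) and CH2CO2Et (C17, C19), O8 and O9 syn | CC(C)[Si](C(C)C)(C(C)C)C#CCC[C@@H](O[Si](CC)(CC)CC)[C@@]1(C)C=C[C@@H](OC(C)(C)O2)[C@]2(C)[C@@H]1[C@@H](OCc3ccc(OC)cc3)[C@](O)(CC(=O)OCC)C=C | intermediate
33 | lithium carboxylate of 32 | CC(C)[Si](C(C)C)(C(C)C)C#CCC[C@@H](O[Si](CC)(CC)CC)[C@@]1(C)C=C[C@@H](OC(C)(C)O2)[C@]2(C)[C@@H]1[C@@H](OCc3ccc(OC)cc3)[C@](O)(CC(=O)O[Li])C=C | intermediate
34 | iodolactone: γ-lactone C19(=O)-O-C7 with CH2I on C7 cis to the 8-OH | CC(C)[Si](C(C)C)(C(C)C)C#CCC[C@@H](O[Si](CC)(CC)CC)[C@@]1(C)C=C[C@@H](OC(C)(C)O2)[C@]2(C)[C@@H]1[C@@H](OCc3ccc(OC)cc3)[C@]4(O)CC(=O)O[C@H]4CI | intermediate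
35 | dilithium alkoxide enolate of 34 | CC(C)[Si](C(C)C)(C(C)C)C#CCC[C@@H](O[Si](CC)(CC)CC)[C@@]1(C)C=C[C@@H](OC(C)(C)O2)[C@]2(C)[C@@H]1[C@@H](OCc3ccc(OC)cc3)[C@]4(O[Li])C=C(O[Li])O[C@H]4CI | intermediate
36 | 34 methylated at C17 (17R, Me-18 cis to the 8-OH) | CC(C)[Si](C(C)C)(C(C)C)C#CCC[C@@H](O[Si](CC)(CC)CC)[C@@]1(C)C=C[C@@H](OC(C)(C)O2)[C@]2(C)[C@@H]1[C@@H](OCc3ccc(OC)cc3)[C@]4(O)[C@@H](C)C(=O)O[C@H]4CI | intermediate
37 | C6 acetate (CH2I of 36 replaced by CH2OAc) | CC(C)[Si](C(C)C)(C(C)C)C#CCC[C@@H](O[Si](CC)(CC)CC)[C@@]1(C)C=C[C@@H](OC(C)(C)O2)[C@]2(C)[C@@H]1[C@@H](OCc3ccc(OC)cc3)[C@]4(O)[C@@H](C)C(=O)O[C@H]4COC(C)=O | intermediate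
38 | silver acetylide of 39 | [Ag]C#CCC[C@@H](O[Si](CC)(CC)CC)[C@@]1(C)C=C[C@@H](OC(C)(C)O2)[C@]2(C)[C@@H]1[C@@H](OCc3ccc(OC)cc3)[C@]4(O)[C@@H](C)C(=O)O[C@H]4COC(C)=O | intermediate
39 | 37 without the triisopropylsilyl group (terminal alkyne C5≡C16) | C#CCC[C@@H](O[Si](CC)(CC)CC)[C@@]1(C)C=C[C@@H](OC(C)(C)O2)[C@]2(C)[C@@H]1[C@@H](OCc3ccc(OC)cc3)[C@]4(O)[C@@H](C)C(=O)O[C@H]4COC(C)=O | intermediate
40 | 39 with free 9-OH | C#CCC[C@@H](O[Si](CC)(CC)CC)[C@@]1(C)C=C[C@@H](OC(C)(C)O2)[C@]2(C)[C@@H]1[C@@H](O)[C@]4(O)[C@@H](C)C(=O)O[C@H]4COC(C)=O | intermediate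
41 | pentaol (free 2-, 8-, 9-, 11- and 12-OH) with C6 acetate | C#CCC[C@@H](O)[C@@]1(C)C=C[C@@H](O)[C@@](C)(O)[C@@H]1[C@@H](O)[C@]2(O)[C@@H](C)C(=O)O[C@H]2COC(C)=O | intermediate
42 | 2,6,9,12-tetraacetate with free tertiary 8- and 11-OH | C#CCC[C@@H](OC(C)=O)[C@@]1(C)C=C[C@@H](OC(C)=O)[C@@](C)(O)[C@@H]1[C@@H](OC(C)=O)[C@]2(O)[C@@H](C)C(=O)O[C@H]2COC(C)=O | intermediate
43 | 42 with the alkyne converted to CH2=C(SiEt3)- | C=C([Si](CC)(CC)CC)CC[C@@H](OC(C)=O)[C@@]1(C)C=C[C@@H](OC(C)=O)[C@@](C)(O)[C@@H]1[C@@H](OC(C)=O)[C@]2(O)[C@@H](C)C(=O)O[C@H]2COC(C)=O | intermediate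
44 | 2-iodoalkene CH2=C(I)- tetraacetate | C=C(I)CC[C@@H](OC(C)=O)[C@@]1(C)C=C[C@@H](OC(C)=O)[C@@](C)(O)[C@@H]1[C@@H](OC(C)=O)[C@]2(O)[C@@H](C)C(=O)O[C@H]2COC(C)=O | intermediate
45 | 44 with the primary C6 acetate hydrolysed (CH2OH) | C=C(I)CC[C@@H](OC(C)=O)[C@@]1(C)C=C[C@@H](OC(C)=O)[C@@](C)(O)[C@@H]1[C@@H](OC(C)=O)[C@]2(O)[C@@H](C)C(=O)O[C@H]2CO | intermediate
46 | C6 aldehyde | C=C(I)CC[C@@H](OC(C)=O)[C@@]1(C)C=C[C@@H](OC(C)=O)[C@@](C)(O)[C@@H]1[C@@H](OC(C)=O)[C@]2(O)[C@@H](C)C(=O)O[C@H]2C=O | intermediate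
47 | 6-dechloro-6-hydroxy target, both C6 epimers (ten-membered ring closed) | C=C1CC[C@@H](OC(C)=O)[C@@]2(C)C=C[C@@H](OC(C)=O)[C@@](C)(O)[C@@H]2[C@@H](OC(C)=O)[C@]2(O)[C@@H](C)C(=O)O[C@H]2C1O | intermediate
48 | C6 ketone (5(16)-en-6-one) | C=C1CC[C@@H](OC(C)=O)[C@@]2(C)C=C[C@@H](OC(C)=O)[C@@](C)(O)[C@@H]2[C@@H](OC(C)=O)[C@]2(O)[C@@H](C)C(=O)O[C@H]2C1=O | intermediate
49 | (6R)-allylic alcohol | C=C1CC[C@@H](OC(C)=O)[C@@]2(C)C=C[C@@H](OC(C)=O)[C@@](C)(O)[C@@H]2[C@@H](OC(C)=O)[C@]2(O)[C@@H](C)C(=O)O[C@H]2[C@@H]1O | intermediate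
50 | CNP0259091.2: (1S,2R,6S,7R,8R,9R,10S,11S,12R,17R)-2,9,12-triacetoxy-6-chloro-8,11-dihydroxybriara-5(16),13-diene 19,7-γ-lactone | C=C1CC[C@@H](OC(C)=O)[C@@]2(C)C=C[C@@H](OC(C)=O)[C@@](C)(O)[C@@H]2[C@@H](OC(C)=O)[C@]2(O)[C@@H](C)C(=O)O[C@H]2[C@H]1Cl | target

**Totals and risks**

Total step count: 35. Longest linear sequence: 35 steps (1 to 50); compounds 3, 5, 13 and 30 enter as small achiral inputs.

The three steps most likely to fail:

Step 32 (chromium-mediated closure of the ten-membered ring). If the cyclisation is poor, the ring is closed by nickel-catalysed reductive alkyne–aldehyde macrocyclisation instead. This fallback sets out from 42 and returns at 47. The same lipase hydrolysis applied to 42 gives the alkynyl primary alcohol F1, and Dess–Martin oxidation gives the ynal F2. Ni(cod)2 with the bulky carbene ligand IPr and Et3SiH in toluene at high dilution then joins the internal alkyne carbon C5 to C6 and gives the exo-methylene macrocycle as its C6 triethylsilyl ether F3. HF·pyridine in THF returns 47, and the route resumes at step 33.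

Step 34 (C6 configuration by reduction of the macrocyclic enone). If reagent control is overridden by the ring, the substrate-preferred epimer is accepted and inverted. This fallback sets out from 48 and returns at 49. Luche reduction (NaBH4, CeCl3·7H2O, MeOH, −78 °C) gives the (6S)-allylic alcohol F4. Mitsunobu inversion with chloroacetic acid (PPh3, DIAD, toluene, 0 °C) gives the (6R)-chloroacetate F5. Thiourea with NaHCO3 in EtOH removes the chloroacetyl group in the presence of the three acetates and delivers 49.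

Step 35 (invertive deoxychlorination; risks are allylic transposition, elimination and ion-pair scrambling). If the one-pot oxyphosphonium method fails, activation and displacement are separated. This fallback sets out from 49 and returns at 50. Methanesulfonic anhydride with 2,6-lutidine in CH2Cl2 at −30 °C (chloride-free) gives the (6R)-methanesulfonate F6. Bu4NCl in acetone at −20 to 0 °C then displaces it by SN2 with inversion to give 50.

**Further compounds**

F1 | step 32 | 2,9,12-triacetate of the terminal alkyne with free C6 primary alcohol (42 without its primary acetate) | C#CCC[C@@H](OC(C)=O)[C@@]1(C)C=C[C@@H](OC(C)=O)[C@@](C)(O)[C@@H]1[C@@H](OC(C)=O)[C@]2(O)[C@@H](C)C(=O)O[C@H]2CO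
F2 | step 32 | ynal: F1 with CH2OH oxidised to the C6 aldehyde | C#CCC[C@@H](OC(C)=O)[C@@]1(C)C=C[C@@H](OC(C)=O)[C@@](C)(O)[C@@H]1[C@@H](OC(C)=O)[C@]2(O)[C@@H](C)C(=O)O[C@H]2C=O
F3 | step 32 | C6 triethylsilyl ether of 47 (both C6 epimers) | C=C1CC[C@@H](OC(C)=O)[C@@]2(C)C=C[C@@H](OC(C)=O)[C@@](C)(O)[C@@H]2[C@@H](OC(C)=O)[C@]2(O)[C@@H](C)C(=O)O[C@H]2C1O[Si](CC)(CC)CC
F4 | step 34 | (6S)-allylic alcohol, C6 epimer of 49 | C=C1CC[C@@H](OC(C)=O)[C@@]2(C)C=C[C@@H](OC(C)=O)[C@@](C)(O)[C@@H]2[C@@H](OC(C)=O)[C@]2(O)[C@@H](C)C(=O)O[C@H]2[C@H]1O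
F5 | step 34 | (6R)-chloroacetate of 49 | C=C1CC[C@@H](OC(C)=O)[C@@]2(C)C=C[C@@H](OC(C)=O)[C@@](C)(O)[C@@H]2[C@@H](OC(C)=O)[C@]2(O)[C@@H](C)C(=O)O[C@H]2[C@@H]1OC(=O)CCl
F6 | step 35 | (6R)-methanesulfonate of 49 | C=C1CC[C@@H](OC(C)=O)[C@@]2(C)C=C[C@@H](OC(C)=O)[C@@](C)(O)[C@@H]2[C@@H](OC(C)=O)[C@]2(O)[C@@H](C)C(=O)O[C@H]2[C@@H]1OS(C)(=O)=O
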